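**Retrosynthetic overview**
- The target comes from a tris-silyl ether by desilylation; its tetrasubstituted enal comes from the ring ketone by isopropenyl addition and oxidative 1,3-transposition.
- The bis-allylic carbinol is cut into a ring-bound (E)-2-methyl-enal and an (E)-alkenylzinc made from the alkyne of (S)-citronellal; the enal comes from a 3-carbon aldehyde arm by Wittig olefination.
- Key disconnection: the bond from the quaternary ring carbon to that aldehyde arm is made by conjugate addition of a propanal homoenolate equivalent (β-carbon nucleophile) to the β-carbon of a 4-silyloxy-3,4-dimethylcyclohexenone; the enolate is allylated in the same pot (the allyl group becomes the 3-hydroxypropyl arm).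
- The enone comes from 2-methylcyclohex-2-en-1-one by catalytic asymmetric methyl addition, silylation and allylic oxidation.
- Rings: the single carbocycle is bought with the first starting material; no ring is formed in the route.

Assumption: each chiral ligand is used as the antipode that gives the configuration stated (S carbinol in step 1; Si-face addition in step 8); minor isomers are removed by chromatography.

**Step 1**
Reactants: 1 2-methylcyclohex-2-en-1-one
Product: 2 (1S)-1,2-dimethylcyclohex-2-en-1-ol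
Conditions: ZnMe2, Ti(OiPr)4, trans-cyclohexane-1,2-diamine-derived bis(hydroxycamphorsulfonamide) ligand (10 mol %), toluene/hexane, 25 °C; aq NH4Cl
Reagents that add atoms: dimethylzinc, C[Zn]C
Why: Catalytic enantioselective 1,2-addition of a methylzinc reagent to a cyclic enone under titanium bis(sulfonamide)-diol catalysis; the catalyst tells the methyl-bearing sp2 flank from the CH2 flank, so methyl adds to one carbonyl face and sets the tertiary carbinol as S.

**Step 2**
Reactants: 2 (1S)-1,2-dimethylcyclohex-2-en-1-ol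
Product: 3 triethyl{[(1S)-1,2-dimethylcyclohex-2-en-1-yl]oxy}silane
Conditions: Et3SiOTf, 2,6-lutidine, CH2Cl2, −78 to 0 °C
Reagents that add atoms: triethylsilyl trifluoromethanesulfonate, CC[Si](CC)(CC)OS(=O)(=O)C(F)(F)F
Why: Silylation of a tertiary alcohol with a silyl triflate and hindered base at low temperature avoids ionisation of the allylic carbinol and gives the bulky group needed for facial control in step 4.

**Step 3**
Reactants: 3 triethyl{[(1S)-1,2-dimethylcyclohex-2-en-1-yl]oxy}silane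
Product: 4 (4S)-3,4-dimethyl-4-[(triethylsilyl)oxy]cyclohex-2-en-1-one
Conditions: Rh2(cap)4 (cap = caprolactamate, 1 mol %), t-BuOOH, K2CO3, CH2Cl2, 25 °C
Reagents that add atoms: tert-butyl hydroperoxide, CC(C)(C)OO
Why: Radical allylic C–H oxidation takes the only ring allylic CH2 to the enone carbonyl, while the silyl ether and the stereocentre are untouched.

**Step 4 (key step)**
Reactants: 4 (4S)-3,4-dimethyl-4-[(triethylsilyl)oxy]cyclohex-2-en-1-one; 5 2-(2-bromoethyl)-1,3-dioxolane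
Product: 9 (2S,3S,4S)-3-[2-(1,3-dioxolan-2-yl)ethyl]-3,4-dimethyl-2-(prop-2-en-1-yl)-4-[(triethylsilyl)oxy]cyclohexan-1-one, via Grignard reagent 6 (not isolated), via silyl enol ether 7 (not isolated), via lithium enolate 8 (not isolated)
Conditions: 5, Mg, THF, 25 °C; CuBr·SMe2 (20 mol %), Me3SiCl, HMPA, 4, THF, −78 to −30 °C; Et3N/pentane, filter, evaporate; MeLi, THF, 0 °C; allyl iodide, HMPA, −78 to 0 °C
Reagents that add atoms: allyl iodide, C=CCI
Why: Copper-catalysed, Me3SiCl-accelerated conjugate addition of a propanal homoenolate equivalent joins its β-carbon to the enone β-carbon anti to the bulky triethylsilyloxy group (sets the quaternary C3), and the regiospecific lithium enolate released by MeLi is C-allylated axially, anti to the just-installed pseudo-axial chain (sets C2 trans to that chain).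

**Step 5**
Reactants: 9 (2S,3S,4S)-3-[2-(1,3-dioxolan-2-yl)ethyl]-3,4-dimethyl-2-(prop-2-en-1-yl)-4-[(triethylsilyl)oxy]cyclohexan-1-one
Product: 10 3-[(1S,2S,6S)-1,6-dimethyl-3-oxo-2-(prop-2-en-1-yl)-6-[(triethylsilyl)oxy]cyclohexyl]propanal
Conditions: pyridinium p-toluenesulfonate (cat.), acetone/H2O, 40 °C
Reagents that add atoms: water, O
Why: Mild acid-catalysed acetal hydrolysis unmasks the aldehyde; the hindered tertiary silyl ether survives and the weak acid does not trigger aldol closure onto the ketone.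

**Step 6**
Reactants: 10 3-[(1S,2S,6S)-1,6-dimethyl-3-oxo-2-(prop-2-en-1-yl)-6-[(triethylsilyl)oxy]cyclohexyl]propanal
Product: 11 (2E)-5-[(1S,2S,6S)-1,6-dimethyl-3-oxo-2-(prop-2-en-1-yl)-6-[(triethylsilyl)oxy]cyclohexyl]-2-methylpent-2-enal
Conditions: Ph3P=C(Me)CHO, toluene, 90 °C
Reagents that add atoms: 2-(triphenylphosphoranylidene)propanal, CC(C=O)=P(c1ccccc1)(c1ccccc1)c1ccccc1
Why: Wittig olefination with a stabilised formyl ylide reacts only with the aldehyde (the hindered ketone is inert) and gives the E trisubstituted enal under thermodynamic control of the oxaphosphetane.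

**Step 7**
Reactants: 12 (3S)-3,7-dimethyloct-6-enal ((S)-citronellal)
Product: 14 (3S)-3,7-dimethyloct-6-en-1-yne, via enol nonaflate 13 (not isolated)
Conditions: n-C4F9SO2F, tert-butylimino-tri(pyrrolidino)phosphorane, DMF, −20 to 25 °C
Reagents that add atoms: none
Why: One-pot nonaflation–elimination of an enolisable aldehyde gives the terminal alkyne with the same carbon count; the stereocentre is β to the carbonyl and is not touched.

**Step 8**
Reactants: 11 (2E)-5-[(1S,2S,6S)-1,6-dimethyl-3-oxo-2-(prop-2-en-1-yl)-6-[(triethylsilyl)oxy]cyclohexyl]-2-methylpent-2-enal; 14 (3S)-3,7-dimethyloct-6-en-1-yne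
Product: 17 (2S,3S,4S)-3-[(3E,5S,6E,8S)-5-hydroxy-4,8,12-trimethyltrideca-3,6,11-trien-1-yl]-3,4-dimethyl-2-(prop-2-en-1-yl)-4-[(triethylsilyl)oxy]cyclohexan-1-one, via alkenylborane 15 (not isolated), via alkenylzinc 16 (not isolated)
Conditions: BH3·SMe2, cyclohexene, toluene, 0 °C; 14, 0 to 25 °C; ZnMe2, −78 °C; (−)-3-exo-morpholinoisoborneol (10 mol %), 11, −30 to −10 °C; aq NH4Cl
Reagents that add atoms: none
Why: Syn anti-Markovnikov hydroboration of the terminal alkyne gives the E-alkenylborane, boron-to-zinc transmetalation follows, and the amino-alcohol-catalysed enantioselective alkenylzinc addition (Oppolzer-type) attacks the Si face of the aldehyde to set the carbinol S; the ketone does not react.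

**Step 9**
Reactants: 17 (2S,3S,4S)-3-[(3E,5S,6E,8S)-5-hydroxy-4,8,12-trimethyltrideca-3,6,11-trien-1-yl]-3,4-dimethyl-2-(prop-2-en-1-yl)-4-[(triethylsilyl)oxy]cyclohexan-1-one
Product: 19 (2S,3S,4S)-3-[(3E,5S,6E,8S)-5-hydroxy-4,8,12-trimethyltrideca-3,6,11-trien-1-yl]-2-(3-hydroxypropyl)-3,4-dimethyl-4-[(triethylsilyl)oxy]cyclohexan-1-one, via organoborane 18 (not isolated)
Conditions: 9-BBN (2.5 equiv), THF, 0 to 25 °C; 30% H2O2, aq NaHCO3, 0 to 25 °C
Reagents that add atoms: hydrogen peroxide, OO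
Why: Chemoselective hydroboration–oxidation: the bulky borane adds anti-Markovnikov only to the monosubstituted terminal alkene, because the internal and trisubstituted alkenes and the hindered ketone react far more slowly, and oxidation gives the primary alcohol.

**Step 10**
Reactants: 19 (2S,3S,4S)-3-[(3E,5S,6E,8S)-5-hydroxy-4,8,12-trimethyltrideca-3,6,11-trien-1-yl]-2-(3-hydroxypropyl)-3,4-dimethyl-4-[(triethylsilyl)oxy]cyclohexan-1-one
Product: 20 (2S,3S,4S)-2-{3-[(tert-butyldimethylsilyl)oxy]propyl}-3-[(3E,5S,6E,8S)-5-[(tert-butyldimethylsilyl)oxy]-4,8,12-trimethyltrideca-3,6,11-trien-1-yl]-3,4-dimethyl-4-[(triethylsilyl)oxy]cyclohexan-1-one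
Conditions: t-BuMe2SiCl, imidazole, DMF, 25 °C
Reagents that add atoms: tert-butyldimethylsilyl chloride, CC(C)(C)[Si](C)(C)Cl
Why: Silylation of the primary and the secondary allylic hydroxyl in one operation under conditions that do not enolise the ketone; this shields both alcohols from the oxidant of step 12.

**Step 11**
Reactants: 20 (2S,3S,4S)-2-{3-[(tert-butyldimethylsilyl)oxy]propyl}-3-[(3E,5S,6E,8S)-5-[(tert-butyldimethylsilyl)oxy]-4,8,12-trimethyltrideca-3,6,11-trien-1-yl]-3,4-dimethyl-4-[(triethylsilyl)oxy]cyclohexan-1-one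
Product: 21 (2S,3S,4S)-2-{3-[(tert-butyldimethylsilyl)oxy]propyl}-3-[(3E,5S,6E,8S)-5-[(tert-butyldimethylsilyl)oxy]-4,8,12-trimethyltrideca-3,6,11-trien-1-yl]-3,4-dimethyl-1-(prop-1-en-2-yl)-4-[(triethylsilyl)oxy]cyclohexan-1-ol (C1 epimers)
Conditions: CH2=C(Me)MgBr, CeCl3, THF, −78 to 0 °C
Reagents that add atoms: isopropenylmagnesium bromide, CC(=C)[Mg]Br
Why: 1,2-Addition of an organocerium reagent (Imamoto conditions) to the hindered, enolisable ketone proceeds without enolisation or epimerisation at C2; the new carbinol configuration is irrelevant because this carbon becomes sp2 in step 12.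

**Step 12**
Reactants: 21 (2S,3S,4S)-2-{3-[(tert-butyldimethylsilyl)oxy]propyl}-3-[(3E,5S,6E,8S)-5-[(tert-butyldimethylsilyl)oxy]-4,8,12-trimethyltrideca-3,6,11-trien-1-yl]-3,4-dimethyl-1-(prop-1-en-2-yl)-4-[(triethylsilyl)oxy]cyclohexan-1-ol
Product: 22 (2Z)-2-[(2R,3S,4S)-2-{3-[(tert-butyldimethylsilyl)oxy]propyl}-3-[(3E,5S,6E,8S)-5-[(tert-butyldimethylsilyl)oxy]-4,8,12-trimethyltrideca-3,6,11-trien-1-yl]-3,4-dimethyl-4-[(triethylsilyl)oxy]cyclohexylidene]propanal
Conditions: [C5H5NH][CrO3Cl] (pyridinium chlorochromate), 4 Å molecular sieves, CH2Cl2, 25 °C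
Reagents that add atoms: none
Why: Babler–Dauben oxidative 1,3-transposition: the tertiary allylic chromate ester undergoes a [3,3] shift to the primary allylic chromate, which is oxidised to the tetrasubstituted enal; the Z isomer (CHO syn to C2, whose chain is axial, and methyl syn to the ring CH2) is expected to dominate because it minimises allylic 1,3-strain.

**Step 13**
Reactants: 22 (2Z)-2-[(2R,3S,4S)-2-{3-[(tert-butyldimethylsilyl)oxy]propyl}-3-[(3E,5S,6E,8S)-5-[(tert-butyldimethylsilyl)oxy]-4,8,12-trimethyltrideca-3,6,11-trien-1-yl]-3,4-dimethyl-4-[(triethylsilyl)oxy]cyclohexylidene]propanal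
Product: 23 (2Z)-2-[(2R,3S,4S)-4-hydroxy-2-(3-hydroxypropyl)-3-[(3E,5S,6E,8S)-5-hydroxy-4,8,12-trimethyltrideca-3,6,11-trien-1-yl]-3,4-dimethylcyclohexylidene]propanal (target, CNP0323596.2)
Conditions: HF·pyridine, pyridine, THF, 0 to 25 °C
Reagents that add atoms: none
Why: Fluoride-mediated cleavage of all three silyl ethers under buffered conditions that leave the enal, the bis-allylic alcohol and the γ-stereocentre of the enal untouched.

**Compound list**
1 | 2-methylcyclohex-2-en-1-one | CC1=CCCCC1=O | starting material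
2 | (1S)-1,2-dimethylcyclohex-2-en-1-ol | CC1=CCCC[C@]1(C)O | intermediate
3 | triethyl{[(1S)-1,2-dimethylcyclohex-2-en-1-yl]oxy}silane | CC1=CCCC[C@]1(C)O[Si](CC)(CC)CC | intermediate
4 | (4S)-3,4-dimethyl-4-[(triethylsilyl)oxy]cyclohex-2-en-1-one | CC1=CC(=O)CC[C@]1(C)O[Si](CC)(CC)CC | intermediate
5 | 2-(2-bromoethyl)-1,3-dioxolane | BrCCC1OCCO1 | starting material
6 | [2-(1,3-dioxolan-2-yl)ethyl]magnesium bromide | Br[Mg]CCC1OCCO1 | intermediate
7 | {[(3S,4S)-3-[2-(1,3-dioxolan-2-yl)ethyl]-3,4-dimethyl-4-[(triethylsilyl)oxy]cyclohex-1-en-1-yl]oxy}trimethylsilane | C1(OCCO1)CC[C@@]2(C)C=C(O[Si](C)(C)C)CC[C@]2(C)O[Si](CC)(CC)CC | intermediate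
8 | lithium (3S,4S)-3-[2-(1,3-dioxolan-2-yl)ethyl]-3,4-dimethyl-4-[(triethylsilyl)oxy]cyclohex-1-en-1-olate | C1(OCCO1)CC[C@@]2(C)C=C(O[Li])CC[C@]2(C)O[Si](CC)(CC)CC | intermediate
9 | (2S,3S,4S)-3-[2-(1,3-dioxolan-2-yl)ethyl]-3,4-dimethyl-2-(prop-2-en-1-yl)-4-[(triethylsilyl)oxy]cyclohexan-1-one | C1(OCCO1)CC[C@@]2(C)[C@H](CC=C)C(=O)CC[C@]2(C)O[Si](CC)(CC)CC | intermediate
10 | 3-[(1S,2S,6S)-1,6-dimethyl-3-oxo-2-(prop-2-en-1-yl)-6-[(triethylsilyl)oxy]cyclohexyl]propanal | O=CCC[C@@]1(C)[C@H](CC=C)C(=O)CC[C@]1(C)O[Si](CC)(CC)CC | intermediate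
11 | (2E)-5-[(1S,2S,6S)-1,6-dimethyl-3-oxo-2-(prop-2-en-1-yl)-6-[(triethylsilyl)oxy]cyclohexyl]-2-methylpent-2-enal | O=C/C(C)=C/CC[C@@]1(C)[C@H](CC=C)C(=O)CC[C@]1(C)O[Si](CC)(CC)CC | intermediate
12 | (3S)-3,7-dimethyloct-6-enal ((S)-citronellal) | CC(C)=CCC[C@H](C)CC=O | starting material
13 | (3S)-3,7-dimethylocta-1,6-dien-1-yl nonafluorobutane-1-sulfonate (E/Z mixture) | CC(C)=CCC[C@H](C)C=COS(=O)(=O)C(F)(F)C(F)(F)C(F)(F)C(F)(F)F | intermediate
14 | (3S)-3,7-dimethyloct-6-en-1-yne | CC(C)=CCC[C@H](C)C#C | intermediate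
15 | dicyclohexyl[(1E,3S)-3,7-dimethylocta-1,6-dien-1-yl]borane | CC(C)=CCC[C@H](C)/C=C/B(C1CCCCC1)C1CCCCC1 | intermediate
16 | [(1E,3S)-3,7-dimethylocta-1,6-dien-1-yl](methyl)zinc | CC(C)=CCC[C@H](C)/C=C/[Zn]C | intermediate
17 | (2S,3S,4S)-3-[(3E,5S,6E,8S)-5-hydroxy-4,8,12-trimethyltrideca-3,6,11-trien-1-yl]-3,4-dimethyl-2-(prop-2-en-1-yl)-4-[(triethylsilyl)oxy]cyclohexan-1-one | CC(C)=CCC[C@H](C)/C=C/[C@H](O)/C(C)=C/CC[C@@]1(C)[C@H](CC=C)C(=O)CC[C@]1(C)O[Si](CC)(CC)CC | intermediate
18 | B-alkyl-9-borabicyclo[3.3.1]nonane adduct of 17 at the terminal alkene carbon, with the 5-hydroxyl as its 9-borabicyclononyl borinate | CC(C)=CCC[C@H](C)/C=C/[C@H](OB1C2CCCC1CCC2)/C(C)=C/CC[C@@]1(C)[C@H](CCCB2C3CCCC2CCC3)C(=O)CC[C@]1(C)O[Si](CC)(CC)CC | intermediate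
19 | (2S,3S,4S)-3-[(3E,5S,6E,8S)-5-hydroxy-4,8,12-trimethyltrideca-3,6,11-trien-1-yl]-2-(3-hydroxypropyl)-3,4-dimethyl-4-[(triethylsilyl)oxy]cyclohexan-1-one | CC(C)=CCC[C@H](C)/C=C/[C@H](O)/C(C)=C/CC[C@@]1(C)[C@H](CCCO)C(=O)CC[C@]1(C)O[Si](CC)(CC)CC | intermediate
20 | (2S,3S,4S)-2-{3-[(tert-butyldimethylsilyl)oxy]propyl}-3-[(3E,5S,6E,8S)-5-[(tert-butyldimethylsilyl)oxy]-4,8,12-trimethyltrideca-3,6,11-trien-1-yl]-3,4-dimethyl-4-[(triethylsilyl)oxy]cyclohexan-1-one | CC(C)=CCC[C@H](C)/C=C/[C@H](O[Si](C)(C)C(C)(C)C)/C(C)=C/CC[C@@]1(C)[C@H](CCCO[Si](C)(C)C(C)(C)C)C(=O)CC[C@]1(C)O[Si](CC)(CC)CC | intermediate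
21 | (2S,3S,4S)-2-{3-[(tert-butyldimethylsilyl)oxy]propyl}-3-[(3E,5S,6E,8S)-5-[(tert-butyldimethylsilyl)oxy]-4,8,12-trimethyltrideca-3,6,11-trien-1-yl]-3,4-dimethyl-1-(prop-1-en-2-yl)-4-[(triethylsilyl)oxy]cyclohexan-1-ol (C1 epimers, centre left undefined) | CC(C)=CCC[C@H](C)/C=C/[C@H](O[Si](C)(C)C(C)(C)C)/C(C)=C/CC[C@@]1(C)[C@H](CCCO[Si](C)(C)C(C)(C)C)C(O)(C(C)=C)CC[C@]1(C)O[Si](CC)(CC)CC | intermediate
22 | (2Z)-2-[(2R,3S,4S)-2-{3-[(tert-butyldimethylsilyl)oxy]propyl}-3-[(3E,5S,6E,8S)-5-[(tert-butyldimethylsilyl)oxy]-4,8,12-trimethyltrideca-3,6,11-trien-1-yl]-3,4-dimethyl-4-[(triethylsilyl)oxy]cyclohexylidene]propanal | CC(C)=CCC[C@H](C)/C=C/[C@H](O[Si](C)(C)C(C)(C)C)/C(C)=C/CC[C@@]1(C)[C@H](CCCO[Si](C)(C)C(C)(C)C)/C(=C(/C)C=O)CC[C@]1(C)O[Si](CC)(CC)CC | intermediate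
23 | (2Z)-2-[(2R,3S,4S)-4-hydroxy-2-(3-hydroxypropyl)-3-[(3E,5S,6E,8S)-5-hydroxy-4,8,12-trimethyltrideca-3,6,11-trien-1-yl]-3,4-dimethylcyclohexylidene]propanal | CC(C)=CCC[C@H](C)/C=C/[C@H](O)/C(C)=C/CC[C@@]1(C)[C@H](CCCO)/C(=C(/C)C=O)CC[C@]1(C)O | target

**Totals**
Total step count: 13. Longest linear sequence: 12 steps (steps 1 to 6 and 8 to 13, from compound 1); step 7 is the one-step side branch.

**Three steps most likely to fail**

Step 4. The β-carbon of 4 carries a methyl group and sits next to a fully substituted carbon, so the cuprate may add slowly or attack the carbonyl instead. The facial preference of the allylation at C2 is also only moderate. Fallback: the acceptor is made doubly activated and the allyl group is delivered by decarboxylative allylation. Setting out from 4, α-iodination (I2, pyridine, CH2Cl2) gives the 2-iodoenone F1. Carbonylation in allyl alcohol (PdCl2(PPh3)2, CO, Et3N) gives the alkylidene β-keto allyl ester F2. The far more electrophilic F2 takes up the cuprate made from 6 and CuBr·SMe2 at −78 °C, again anti to the silyloxy group, to give the allyl β-keto ester F3. Treating F3 with Pd(PPh3)4 in THF (Tsuji decarboxylative allylation) releases the regiospecific enolate and allylates it, and the route is rejoined at 9.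

Step 8. The enantioface control on an α-methyl enal carrying a remote ketone and a terminal alkene may be incomplete, and boron or zinc by-products can promote an unselective background addition. Fallback: the stereocentre is set by reduction instead of by C–C bond formation. Setting out from 11 and 14, the same hydroboration–transmetalation is run without the ligand and gives 17 together with its 5R carbinol epimer F4. MnO2 in CH2Cl2 oxidises only the bis-allylic alcohol of the mixture to the cross-conjugated dienone F5. Reduction of F5 with (R)-2-methyl-CBS-oxazaborolidine and catecholborane at −78 °C, in which the 2-methylalkenyl arm acts as the large group and the hindered ring ketone is slow, returns the route at 17.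

Step 12. The hindered tertiary allylic alcohol may dehydrate instead of transposing, the bis-allylic silyl ether may suffer on the acidic chromium reagent, and the enal may form as an E/Z mixture. The minor geometric isomer and any C2 epimer are expected to move to the natural arrangement on mild base or acid equilibration through the dienol. Fallback: a non-oxidative construction of the enal. Setting out from 20, addition of 1-ethoxyprop-1-en-2-yllithium (from 2-bromo-1-ethoxyprop-1-ene and t-BuLi, with CeCl3, THF, −78 °C) gives the β-ethoxyvinyl carbinol F6. Brief treatment of F6 with 0.1 M HCl in THF/H2O at 0 °C causes hydrolytic allylic transposition with loss of ethanol, and the route is rejoined at 22.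

**Further compounds**
F1 | step 4 | (4S)-2-iodo-3,4-dimethyl-4-[(triethylsilyl)oxy]cyclohex-2-en-1-one | CC1=C(I)C(=O)CC[C@]1(C)O[Si](CC)(CC)CC
F2 | step 4 | prop-2-en-1-yl (3S)-2,3-dimethyl-6-oxo-3-[(triethylsilyl)oxy]cyclohex-1-ene-1-carboxylate | CC1=C(C(=O)OCC=C)C(=O)CC[C@]1(C)O[Si](CC)(CC)CC
F3 | step 4 | prop-2-en-1-yl (2S,3S)-2-[2-(1,3-dioxolan-2-yl)ethyl]-2,3-dimethyl-6-oxo-3-[(triethylsilyl)oxy]cyclohexane-1-carboxylate (C1 epimers) | C1(OCCO1)CC[C@@]2(C)C(C(=O)OCC=C)C(=O)CC[C@]2(C)O[Si](CC)(CC)CC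
F4 | step 8 | (2S,3S,4S)-3-[(3E,5R,6E,8S)-5-hydroxy-4,8,12-trimethyltrideca-3,6,11-trien-1-yl]-3,4-dimethyl-2-(prop-2-en-1-yl)-4-[(triethylsilyl)oxy]cyclohexan-1-one | CC(C)=CCC[C@H](C)/C=C/[C@@H](O)/C(C)=C/CC[C@@]1(C)[C@H](CC=C)C(=O)CC[C@]1(C)O[Si](CC)(CC)CC
F5 | step 8 | (2S,3S,4S)-3,4-dimethyl-2-(prop-2-en-1-yl)-4-[(triethylsilyl)oxy]-3-[(3E,6E,8S)-4,8,12-trimethyl-5-oxotrideca-3,6,11-trien-1-yl]cyclohexan-1-one | CC(C)=CCC[C@H](C)/C=C/C(=O)/C(C)=C/CC[C@@]1(C)[C@H](CC=C)C(=O)CC[C@]1(C)O[Si](CC)(CC)CC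
F6 | step 12 | (2S,3S,4S)-2-{3-[(tert-butyldimethylsilyl)oxy]propyl}-3-[(3E,5S,6E,8S)-5-[(tert-butyldimethylsilyl)oxy]-4,8,12-trimethyltrideca-3,6,11-trien-1-yl]-1-(1-ethoxyprop-1-en-2-yl)-3,4-dimethyl-4-[(triethylsilyl)oxy]cyclohexan-1-ol (C1 epimers) | CC(C)=CCC[C@H](C)/C=C/[C@H](O[Si](C)(C)C(C)(C)C)/C(C)=C/CC[C@@]1(C)[C@H](CCCO[Si](C)(C)C(C)(C)C)C(O)(C(C)=COCC)CC[C@]1(C)O[Si](CC)(CC)CC
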